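The heptane chain is cut between C1, the benzylic CH2 on the catechol ring, and C2. The key step exploits the 1,2-relationship of C2 and the oxygen-bearing stereocentre C3: both are the carbons of a terminal (S)-oxirane ring, opened at C2 by a 3,4-bis(benzyloxy)benzyl copper–magnesium reagent. One operation forges C1–C2 and releases O3 as the only free hydroxyl; the precursor carries C5 as a 1,3-dithiane-masked ketone. After unmasking, O3 directs a samarium-catalysed Evans–Tishchenko reduction with acetaldehyde, which sets C5 anti and leaves the acetate on O3; hydrogenolysis of three benzyl ethers finishes the route.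

Key step: step 3

Remark on locants: C1 is the benzylic carbon on the catechol ring and C7 the benzylic carbon on the 4-hydroxyphenyl ring; the target is the (3R,5R) anti-1,3-diol 3-acetate.

Step 1
Reactants: 1 3-[4-(benzyloxy)phenyl]propanal
Product: 2 2-{2-[4-(benzyloxy)phenyl]ethyl}-1,3-dithiane
Conditions: HS(CH2)3SH (1.1 equiv), BF3·OEt2 (0.2 equiv), CH2Cl2, 0 °C
Reagents that add atoms: propane-1,3-dithiol SCCCS
Why: Lewis-acid-catalysed dithioacetalisation of an unhindered aliphatic aldehyde is reliable and installs the Corey–Seebach acyl-anion equivalent that later becomes the C5 carbonyl; no stereocentre is formed.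

Step 2
Reactants: 2 2-{2-[4-(benzyloxy)phenyl]ethyl}-1,3-dithiane; 3 (S)-epichlorohydrin
Product: 6 (S)-2-{2-[4-(benzyloxy)phenyl]ethyl}-2-(oxiran-2-ylmethyl)-1,3-dithiane, via lithiated dithiane 4 (not isolated), via chlorohydrin lithium alkoxide 5 (not isolated)
Conditions: n-BuLi, THF, −25 °C; then 3, −78 → 25 °C
Reagents that add atoms: none
Why: Corey–Seebach umpolung alkylation: the 2-lithiodithiane opens the oxirane of 3 at its CH2 and the alkoxide formed then displaces chloride (3-exo-tet), so the C–O stereocentre of the chiral-pool reagent is carried over untouched and becomes C3 of the (S)-epoxide.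

Step 3
Reactants: 6 (S)-2-{2-[4-(benzyloxy)phenyl]ethyl}-2-(oxiran-2-ylmethyl)-1,3-dithiane; 7 3,4-bis(benzyloxy)benzyl chloride
Product: 9 (R)-4-[3,4-bis(benzyloxy)phenyl]-1-(2-{2-[4-(benzyloxy)phenyl]ethyl}-1,3-dithian-2-yl)butan-2-ol, via benzylic Grignard reagent 8 (not isolated)
Conditions: 7 added slowly to Mg (excess), THF, 0 °C; then 6, CuI (10 mol %), THF, −40 → 0 °C; H2O/NH4Cl work-up
Reagents that add atoms: none
Why: Magnesium inserts into the benzylic C–Cl bond of 7 and the Grignard reagent 8 transmetalates to copper(I); the benzylcopper species attacks the oxirane of 6 in an SN2 opening at the unsubstituted CH2 (C2), forming C1–C2 and a magnesium alkoxide at C3. The closest known reaction type is the copper-catalysed opening of terminal epoxides by Grignard reagents, here with a benzylic nucleophile. No ring is closed (the three-membered ring is opened) and no new stereocentre is made: the C3–O bond is not touched, so the configuration set by (S)-epichlorohydrin is carried into 9 (the descriptor becomes R only because the CIP priorities change). The step needs regioselectivity for C2 over C3, secured by the monosubstituted oxirane whose C3 sits next to the quaternary dithiane carbon, and chemoselectivity for C–C over halide opening, secured by copper catalysis at low temperature. The dithiane and the benzyl ethers are inert to the reagent, and slow addition of 7 to excess magnesium at 0 °C should limit Wurtz homocoupling.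

Step 4
Reactants: 9 (R)-4-[3,4-bis(benzyloxy)phenyl]-1-(2-{2-[4-(benzyloxy)phenyl]ethyl}-1,3-dithian-2-yl)butan-2-ol
Product: 10 (R)-7-[3,4-bis(benzyloxy)phenyl]-1-[4-(benzyloxy)phenyl]-5-hydroxyheptan-3-one
Conditions: MeI (excess), CaCO3, MeCN/H2O (9:1), 45 °C
Reagents that add atoms: water O
Why: Alkylative dethioacetalisation: S-methylation turns the dithiane into a leaving group and water delivers the carbonyl oxygen under buffered near-neutral conditions, which should spare the β-hydroxy ketone, the benzyl ethers and the C3 stereocentre.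

Step 5
Reactants: 10 (R)-7-[3,4-bis(benzyloxy)phenyl]-1-[4-(benzyloxy)phenyl]-5-hydroxyheptan-3-one
Product: 11 (3R,5R)-1-[3,4-bis(benzyloxy)phenyl]-7-[4-(benzyloxy)phenyl]-5-hydroxyheptan-3-yl acetate
Conditions: MeCHO (6 equiv), SmI2 (0.3 equiv), THF, −10 °C
Reagents that add atoms: acetaldehyde CC=O
Why: Evans–Tishchenko reduction: the samarium(III)-bound hemiacetal formed from O3 and acetaldehyde delivers its hydride intramolecularly to the C5 carbonyl through a chair-like chelated transition state, so C3 controls the new C5 stereocentre as 1,3-anti (5R) and the oxidised hemiacetal carbon stays on O3 as the acetate.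

Step 6
Reactants: 11 (3R,5R)-1-[3,4-bis(benzyloxy)phenyl]-7-[4-(benzyloxy)phenyl]-5-hydroxyheptan-3-yl acetate
Product: 12 (3R,5R)-1-(3,4-dihydroxyphenyl)-5-hydroxy-7-(4-hydroxyphenyl)heptan-3-yl acetate
Conditions: H2 (1 atm), 10% Pd/C, EtOAc, rt
Reagents that add atoms: none
Why: Catalytic hydrogenolysis of the three aryl benzyl ethers under neutral aprotic conditions should leave the secondary acetate in place, since no other C–O bond is benzylic or allylic and acyl migration needs acid or base.

Compound list
1 | 3-[4-(benzyloxy)phenyl]propanal | O=CCCc1ccc(OCc2ccccc2)cc1 | starting material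
2 | 2-{2-[4-(benzyloxy)phenyl]ethyl}-1,3-dithiane | C1CSC(CCc2ccc(OCc3ccccc3)cc2)SC1 | intermediate
3 | (S)-epichlorohydrin, (S)-2-(chloromethyl)oxirane | ClC[C@@H]1CO1 | starting material
4 | 2-lithio-2-{2-[4-(benzyloxy)phenyl]ethyl}-1,3-dithiane (formed in the flask) | [Li]C1(CCc2ccc(OCc3ccccc3)cc2)SCCCS1 | intermediate
5 | lithium (S)-1-chloro-3-(2-{2-[4-(benzyloxy)phenyl]ethyl}-1,3-dithian-2-yl)propan-2-olate (formed in the flask) | [Li]O[C@H](CCl)CC1(CCc2ccc(OCc3ccccc3)cc2)SCCCS1 | intermediate
6 | (S)-2-{2-[4-(benzyloxy)phenyl]ethyl}-2-(oxiran-2-ylmethyl)-1,3-dithiane | C1O[C@H]1CC2(CCc3ccc(OCc4ccccc4)cc3)SCCCS2 | intermediate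
7 | 3,4-bis(benzyloxy)benzyl chloride | ClCc1ccc(OCc2ccccc2)c(OCc2ccccc2)c1 | starting material
8 | [3,4-bis(benzyloxy)benzyl]magnesium chloride (formed in the flask) | Cl[Mg]Cc1ccc(OCc2ccccc2)c(OCc2ccccc2)c1 | intermediate
9 | (R)-4-[3,4-bis(benzyloxy)phenyl]-1-(2-{2-[4-(benzyloxy)phenyl]ethyl}-1,3-dithian-2-yl)butan-2-ol | O[C@H](CCc1ccc(OCc2ccccc2)c(OCc2ccccc2)c1)CC1(CCc2ccc(OCc3ccccc3)cc2)SCCCS1 | intermediate
10 | (R)-7-[3,4-bis(benzyloxy)phenyl]-1-[4-(benzyloxy)phenyl]-5-hydroxyheptan-3-one | O[C@H](CCc1ccc(OCc2ccccc2)c(OCc2ccccc2)c1)CC(=O)CCc1ccc(OCc2ccccc2)cc1 | intermediate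
11 | (3R,5R)-1-[3,4-bis(benzyloxy)phenyl]-7-[4-(benzyloxy)phenyl]-5-hydroxyheptan-3-yl acetate | CC(=O)O[C@H](CCc1ccc(OCc2ccccc2)c(OCc2ccccc2)c1)C[C@H](O)CCc1ccc(OCc2ccccc2)cc1 | intermediate
12 | (3R,5R)-1-(3,4-dihydroxyphenyl)-5-hydroxy-7-(4-hydroxyphenyl)heptan-3-yl acetate | CC(=O)O[C@H](CCc1ccc(O)c(O)c1)C[C@H](O)CCc1ccc(O)cc1 | target

Total step count: 6. Longest linear sequence: 6 steps (1 → 2 → 6 → 9 → 10 → 11 → 12).

Steps most likely to fail

Step 3 (key step). What may go wrong: Wurtz homocoupling while magnesium inserts into the electron-rich benzylic chloride, or opening of the oxirane by halide instead of by carbon. The fallback replaces the organomagnesium reagent by a sulfone-stabilised benzylic carbanion. It sets out from 7, which with PhSO2Na in DMF should give 1,2-bis(benzyloxy)-4-[(phenylsulfonyl)methyl]benzene F1. Its lithio derivative (n-BuLi, THF, −78 °C) opens epoxide 6 in the presence of BF3·OEt2 to the γ-hydroxy sulfone F2, a mixture of epimers at C1. Reductive desulfonylation (Na/Hg, Na2HPO4, MeOH/THF, −20 °C) removes the activating group and comes back to the route at 9.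

Step 2. What may go wrong: direct SN2 displacement of chloride competing with oxirane opening, a path that leads to the enantiomeric epoxide and erodes enantiopurity, and a second alkylation by attack of 4 on the product epoxide. The fallback uses an electrophile with a single reactive site and closes the oxirane in a separate event. It sets out from 2: lithiated dithiane 4 opens tert-butyldimethylsilyl (S)-glycidyl ether at its CH2 to the silyl ether alcohol F3. TBAF in THF frees the 1,2-diol F4. NaH and N-tosylimidazole in THF at 0 °C sulfonylate the primary hydroxyl to the primary tosylate F5 (not isolated), which closes to the epoxide and comes back to the route at 6.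

Step 6. What may go wrong: poisoning of palladium by sulfur residues carried over from steps 1 to 4, which stalls debenzylation, and O3 → O5 acetyl migration during a prolonged reaction. The fallback replaces hydrogenolysis by Lewis-acid dealkylation. It sets out from 11: BCl3 with pentamethylbenzene as cation scavenger in CH2Cl2 at −78 °C should cleave the three aryl benzyl ethers and arrive directly at 12; no new compound is made (F0).

Further compounds
F1 | step 3 | 1,2-bis(benzyloxy)-4-[(phenylsulfonyl)methyl]benzene | O=S(=O)(Cc1ccc(OCc2ccccc2)c(OCc2ccccc2)c1)c1ccccc1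
F2 | step 3 | (2R,4RS)-4-[3,4-bis(benzyloxy)phenyl]-1-(2-{2-[4-(benzyloxy)phenyl]ethyl}-1,3-dithian-2-yl)-4-(phenylsulfonyl)butan-2-ol | O[C@H](CC(c1ccc(OCc2ccccc2)c(OCc2ccccc2)c1)S(=O)(=O)c1ccccc1)CC1(CCc2ccc(OCc3ccccc3)cc2)SCCCS1
F3 | step 2 | (S)-1-(2-{2-[4-(benzyloxy)phenyl]ethyl}-1,3-dithian-2-yl)-3-[(tert-butyldimethylsilyl)oxy]propan-2-ol | O[C@H](CO[Si](C)(C)C(C)(C)C)CC1(CCc2ccc(OCc3ccccc3)cc2)SCCCS1
F4 | step 2 | (S)-3-(2-{2-[4-(benzyloxy)phenyl]ethyl}-1,3-dithian-2-yl)propane-1,2-diol | O[C@H](CO)CC1(CCc2ccc(OCc3ccccc3)cc2)SCCCS1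
F5 | step 2 | (S)-3-(2-{2-[4-(benzyloxy)phenyl]ethyl}-1,3-dithian-2-yl)-2-hydroxypropyl 4-methylbenzenesulfonate | O[C@H](COS(=O)(=O)c1ccc(C)cc1)CC1(CCc2ccc(OCc3ccccc3)cc2)SCCCS1
F0 | step 6 | none | none
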